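**Retrosynthetic overview**

1. Labels (p-menthane): ring C1 (bears C7H3 and Br), C2 (Br), C3, C4, C5, C6; on C4 the side chain C8 (Br, C10H3, C9H2Br). The route rests on ring carbon C4 carrying the fully substituted, heteroatom-bearing C8: C8/C9/C10 are the carbinol end of (R)-citramalic acid 1, C4 and C3 its CH2 and far carboxyl carbon, and C5–C6–C1–C2 are methyl vinyl ketone 6.
2. Target 19 ⇐ tribromo alcohol 18 (C8–OH to C8–Br with retention through a C8/C9 bromonium ion) ⇐ bromohydrin 17 (trans-diaxial Br2 addition to C1=C2) ⇐ epoxide 16 ⇐ diol 14.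
3. 14 ⇐ enol triflate 11 (methyl coupling puts C7 on C1, then acetonide removal) ⇐ enone 9 (conjugate reduction, O-triflation at C1).
4. 9 ⇐ aldehyde 5 + 6: amine-catalysed Michael addition (C4–C5), then aldol condensation (C2–C3) closes the only ring, the cyclohexane; 5 ⇐ 1 by reduction, acetonide formation and oxidation.

Key step: step 4

Assumption: (R)-citramalic acid 1 is used as the free acid (a commercial salt would be acidified and dried first); all equivalents and temperatures are proposed values.

**Route**

Step 1
Reactants: 1 (R)-citramalic acid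
Product: 2 (2R)-2-methylbutane-1,2,4-triol
Conditions: BH3·SMe2 (3.5 equiv), B(OMe)3, THF, 0 °C → rt; MeOH quench
Reagents that add atoms: none
Why: Borane reduction of carboxylic acids (via acyloxyboranes) turns both CO2H groups into CH2OH without touching the tertiary C–O bond, so the (R) configuration of the future C8 is carried over unchanged.

Step 2
Reactants: 2 (2R)-2-methylbutane-1,2,4-triol; 3 2,2-dimethoxypropane
Product: 4 2-[(4R)-2,2,4-trimethyl-1,3-dioxolan-4-yl]ethan-1-ol
Conditions: TsOH·H2O (cat.), acetone, rt; Et3N quench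
Reagents that add atoms: none
Why: Acid-catalysed transketalisation under thermodynamic control favours the five-membered 1,2-acetonide over the 1,3-dioxane through the C8 and C3 hydroxyls, which would hold an axial substituent against an axial ketal methyl, so the primary C3 hydroxyl stays free.

Step 3
Reactants: 4 2-[(4R)-2,2,4-trimethyl-1,3-dioxolan-4-yl]ethan-1-ol
Product: 5 2-[(4R)-2,2,4-trimethyl-1,3-dioxolan-4-yl]acetaldehyde
Conditions: TEMPO (10 mol%), PhI(OAc)2 (1.1 equiv), CH2Cl2, rt
Reagents that add atoms: none
Why: Oxoammonium (TEMPO/PhI(OAc)2) oxidation of the primary alcohol stops at the aldehyde under non-basic conditions that leave the acetonide and the β-oxygenated aldehyde intact.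

Step 4
Reactants: 5 2-[(4R)-2,2,4-trimethyl-1,3-dioxolan-4-yl]acetaldehyde; 6 methyl vinyl ketone
Product: 9 (4R)-4-[(4R)-2,2,4-trimethyl-1,3-dioxolan-4-yl]cyclohex-2-en-1-one, via keto aldehyde 7 (not isolated), via ketol 8 (not isolated)
Conditions: (S)-α,α-diphenylprolinol TMS ether (10 mol%), ethyl 3,4-dihydroxybenzoate (20 mol%), 6 (1.5 equiv), neat, 4 °C; then LiOH (20 mol%), iPrOH, rt
Reagents that add atoms: none
Why: The catalyst condenses with 5 to the E-enamine (C8 is quaternary, so only C4 can become nucleophilic), which adds to the terminal carbon of 6 to form C4–C5; hydrolysis releases keto aldehyde 7 and the catalyst, and LiOH then forms the methyl-ketone enolate, which attacks the aldehyde carbon to form C2–C3 and, after loss of water from ketol 8, gives enone 9. The closest known reaction type is the secondary-amine-catalysed Michael addition of linear and β-branched aldehydes to methyl vinyl ketone followed by base-mediated aldol condensation to 4-substituted cyclohex-2-enones. The cyclohexenone closes in a 6-(enolexo)-exo-trig aldol mode, since closure through the C6 methylene enolate would give a four-membered ring. The new stereocentre C4 is set by the catalyst: the diphenyl(silyloxy)methyl group of the (S)-pyrrolidine shields one face of the s-trans E-enamine, so 6 approaches from the other face, which corresponds to (2S) in 7 and (4R) in 9. The step needs catalyst control to override any bias from the adjacent C8 centre and needs C4 to survive the condensation; the weak phenolic co-catalyst at 4 °C and sub-stoichiometric LiOH at rt are chosen so that neither β-elimination of the ketal oxygen nor epimerisation at C4 sets in, and the C8 oxygen, tied into the five-membered ketal, is a poor leaving group.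

Step 5
Reactants: 9 (4R)-4-[(4R)-2,2,4-trimethyl-1,3-dioxolan-4-yl]cyclohex-2-en-1-one
Product: 11 (4R)-4-[(4R)-2,2,4-trimethyl-1,3-dioxolan-4-yl]cyclohex-1-en-1-yl trifluoromethanesulfonate, via lithium enolate 10 (not isolated)
Conditions: L-Selectride (1.05 equiv), THF, −78 °C; then PhNTf2, −78 → 0 °C
Reagents that add atoms: N-phenylbis(trifluoromethanesulfonimide), O=S(=O)(N(c1ccccc1)S(=O)(=O)C(F)(F)F)C(F)(F)F
Why: 1,4-Reduction of the β-unsubstituted enone by the hindered trialkylborohydride delivers hydride to C3 and gives the C1–C2 enolate 10 regiospecifically, which PhNTf2 sulfonylates on oxygen (enone to enol triflate); no stereocentre is formed, and keeping the double bond on the C2 side is what keeps C4 stereogenic and (R).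

Step 6
Reactants: 11 (4R)-4-[(4R)-2,2,4-trimethyl-1,3-dioxolan-4-yl]cyclohex-1-en-1-yl trifluoromethanesulfonate; 12 methylmagnesium bromide
Product: 13 (4R)-2,2,4-trimethyl-4-[(1R)-4-methylcyclohex-3-en-1-yl]-1,3-dioxolane
Conditions: Fe(acac)3 (5 mol%), THF/NMP, −30 → 0 °C
Reagents that add atoms: none
Why: Iron-catalysed Kumada-type cross-coupling of an alkenyl triflate with a methyl Grignard reagent replaces OTf by CH3 without moving the double bond, which places C7 on C1 and leaves C1=C2; the acetonide is inert.

Step 7
Reactants: 13 (4R)-2,2,4-trimethyl-4-[(1R)-4-methylcyclohex-3-en-1-yl]-1,3-dioxolane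
Product: 14 (2R)-2-[(1R)-4-methylcyclohex-3-en-1-yl]propane-1,2-diol
Conditions: AcOH/H2O (4:1), 40 °C
Reagents that add atoms: none
Why: Acid hydrolysis of the isopropylidene ketal breaks only the ketal C–O bonds, so C8 keeps its configuration, and dilute acetic acid is too weak to hydrate or isomerise the trisubstituted alkene.

Step 8
Reactants: 14 (2R)-2-[(1R)-4-methylcyclohex-3-en-1-yl]propane-1,2-diol
Product: 15 (2R)-2-hydroxy-2-[(1R)-4-methylcyclohex-3-en-1-yl]propyl 4-methylbenzenesulfonate
Conditions: TsCl (1.1 equiv), Et3N, DMAP (cat.), CH2Cl2, 0 °C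
Reagents that add atoms: p-toluenesulfonyl chloride, Cc1ccc(cc1)S(=O)(=O)Cl
Why: Sulfonylation is chemoselective for the unhindered primary C9 hydroxyl over the tertiary C8 hydroxyl.

Step 9
Reactants: 15 (2R)-2-hydroxy-2-[(1R)-4-methylcyclohex-3-en-1-yl]propyl 4-methylbenzenesulfonate
Product: 16 (2R)-2-methyl-2-[(1R)-4-methylcyclohex-3-en-1-yl]oxirane
Conditions: K2CO3, MeOH, 0 °C → rt
Reagents that add atoms: none
Why: Intramolecular Williamson etherification (3-exo-tet) of the C8 alkoxide onto C9 closes the oxirane without breaking the C8–O bond, so C8 stays (R).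

Step 10
Reactants: 16 (2R)-2-methyl-2-[(1R)-4-methylcyclohex-3-en-1-yl]oxirane
Product: 17 (2R)-1-bromo-2-[(1R)-4-methylcyclohex-3-en-1-yl]propan-2-ol
Conditions: LiBr (2 equiv), AcOH (1.5 equiv), THF, rt
Reagents that add atoms: lithium bromide, [Li+].[Br-]
Why: Bromide opens the weakly acid-activated 2,2-disubstituted epoxide by SN2 attack at the unsubstituted C9 (halohydrin formation), which leaves the C8–O bond and its configuration untouched.

Step 11
Reactants: 17 (2R)-1-bromo-2-[(1R)-4-methylcyclohex-3-en-1-yl]propan-2-ol
Product: 18 (2R)-1-bromo-2-[(1R,3S,4S)-3,4-dibromo-4-methylcyclohexyl]propan-2-ol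
Conditions: Br2 (1.05 equiv), CH2Cl2, −78 °C, dark
Reagents that add atoms: bromine, BrBr
Why: Electrophilic anti addition of bromine, in which the bromonium ion of the half-chair with the C4 side chain equatorial is opened by bromide along the trans-diaxial trajectory and both bromonium faces converge on the same diaxial dibromide, sets C1 (S, Br cis to the side chain) and C2 (S, Br trans to it); at −78 °C ion-pair collapse with bromide should outrun capture by the C8 hydroxyl and the kinetic diaxial product should not rearrange.

Step 12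
Reactants: 18 (2R)-1-bromo-2-[(1R,3S,4S)-3,4-dibromo-4-methylcyclohexyl]propan-2-ol
Product: 19 (1S,2S,4R)-1,2-dibromo-4-[(2R)-1,2-dibromopropan-2-yl]-1-methylcyclohexane
Conditions: HBr (anhydrous, excess), CH2Cl2, −30 → 0 °C
Reagents that add atoms: hydrogen bromide, Br
Why: Substitution with neighbouring-bromine participation, in which loss of water from the protonated C8 hydroxyl is assisted by the antiperiplanar C9 bromine and the unsymmetrical C8/C9 bromonium ion is opened by the paired bromide at tertiary C8 on the face the water left, gives net retention (two inversions) and the (8R) bromide, while the earlier ring bromination leaves no alkene for HBr to attack.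

**Compound list**

1 | (R)-citramalic acid, (2R)-2-hydroxy-2-methylbutanedioic acid | C[C@](O)(C(=O)O)CC(=O)O | starting material
2 | (2R)-2-methylbutane-1,2,4-triol | C[C@](O)(CO)CCO | intermediate
3 | 2,2-dimethoxypropane | COC(C)(C)OC | starting material
4 | 2-[(4R)-2,2,4-trimethyl-1,3-dioxolan-4-yl]ethan-1-ol | C[C@]1(COC(C)(C)O1)CCO | intermediate
5 | 2-[(4R)-2,2,4-trimethyl-1,3-dioxolan-4-yl]acetaldehyde | C[C@]1(COC(C)(C)O1)CC=O | intermediate
6 | methyl vinyl ketone | CC(=O)C=C | starting material
7 | (2S)-5-oxo-2-[(4R)-2,2,4-trimethyl-1,3-dioxolan-4-yl]hexanal (Michael adduct, not isolated) | C[C@]1(COC(C)(C)O1)[C@@H](C=O)CCC(C)=O | intermediate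
8 | (4R)-3-hydroxy-4-[(4R)-2,2,4-trimethyl-1,3-dioxolan-4-yl]cyclohexan-1-one (aldol, C3 epimers, not isolated) | C[C@]1(COC(C)(C)O1)[C@@H]2CCC(=O)CC2O | intermediate
9 | (4R)-4-[(4R)-2,2,4-trimethyl-1,3-dioxolan-4-yl]cyclohex-2-en-1-one | C[C@]1(COC(C)(C)O1)[C@@H]2CCC(=O)C=C2 | intermediate
10 | lithium (4R)-4-[(4R)-2,2,4-trimethyl-1,3-dioxolan-4-yl]cyclohex-1-en-1-olate (not isolated) | [Li+].C[C@]1(COC(C)(C)O1)[C@@H]2CCC([O-])=CC2 | intermediate
11 | (4R)-4-[(4R)-2,2,4-trimethyl-1,3-dioxolan-4-yl]cyclohex-1-en-1-yl trifluoromethanesulfonate | C[C@]1(COC(C)(C)O1)[C@@H]2CCC(OS(=O)(=O)C(F)(F)F)=CC2 | intermediate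
12 | methylmagnesium bromide | C[Mg]Br | starting material
13 | (4R)-2,2,4-trimethyl-4-[(1R)-4-methylcyclohex-3-en-1-yl]-1,3-dioxolane | C[C@]1(COC(C)(C)O1)[C@@H]2CCC(C)=CC2 | intermediate
14 | (2R)-2-[(1R)-4-methylcyclohex-3-en-1-yl]propane-1,2-diol | C[C@](O)(CO)[C@@H]1CCC(C)=CC1 | intermediate
15 | (2R)-2-hydroxy-2-[(1R)-4-methylcyclohex-3-en-1-yl]propyl 4-methylbenzenesulfonate | C[C@](O)(COS(=O)(=O)c1ccc(C)cc1)[C@@H]2CCC(C)=CC2 | intermediate
16 | (2R)-2-methyl-2-[(1R)-4-methylcyclohex-3-en-1-yl]oxirane | C[C@]1(CO1)[C@@H]2CCC(C)=CC2 | intermediate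
17 | (2R)-1-bromo-2-[(1R)-4-methylcyclohex-3-en-1-yl]propan-2-ol | C[C@](O)(CBr)[C@@H]1CCC(C)=CC1 | intermediate
18 | (2R)-1-bromo-2-[(1R,3S,4S)-3,4-dibromo-4-methylcyclohexyl]propan-2-ol | C[C@](O)(CBr)[C@@H]1CC[C@](C)(Br)[C@@H](Br)C1 | intermediate
19 | (1S,2S,4R)-1,2-dibromo-4-[(2R)-1,2-dibromopropan-2-yl]-1-methylcyclohexane | C[C@](Br)(CBr)[C@@H]1CC[C@](C)(Br)[C@@H](Br)C1 | target

**Step count and risks**

Total step count: 12. Longest linear sequence: 12 steps (1 → 19).

Steps most likely to fail:

1. Step 12. Ionisation at C8 may run through an open tertiary cation instead of the bridged bromonium ion, which would scramble C8, or divert into elimination or a hydride shift from C4. The fallback gives up substitution at C8; it sets out from bromohydrin 17 and comes back to the route at target 19. Reductive β-elimination of 17 (Zn dust, AcOH/EtOH, 60 °C) should give (4R)-limonene F5. Addition of Br2 (2.1 equiv, CH2Cl2, −78 °C) to both alkenes should then give 19 together with its C8 epimer F6, to be separated by fractional crystallisation or preparative HPLC. The citramalate centre no longer controls C8 on this path, so it is a last resort.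

2. Step 4. The catalyst may fail to override the neighbouring C8 centre, the hindered enamine may add slowly, or C4 may epimerise during the condensation. The fallback removes the need for facial control in the conjugate addition; it sets out from aldehyde 5 and methyl vinyl ketone 6 and comes back to the route at lithium enolate 10, and so at triflate 11. The same Michael–aldol sequence run with an achiral amine (pyrrolidine/benzoic acid, then LiOH) should give 9 mixed with the C4-epimeric enone F1. Hydrogenation (H2, Pd/C, EtOAc) converges both on cyclohexanone F2, in which C4 is no longer stereogenic. Desymmetrising deprotonation with a C2-symmetric chiral lithium amide and in-situ silylation (lithium bis[(S)-1-phenylethyl]amide, LiCl, TMSCl, THF, −100 °C) should give silyl enol ether F3. The S,S base is expected by analogy with 4-tert-butylcyclohexanone, and its enantiomer would be taken if the sense proved opposite. MeLi (THF, 0 °C) then regenerates enolate 10 for triflation as in step 5.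

3. Step 11. The C8 hydroxyl may capture the C1–C2 bromonium ion (bromoetherification to a bridged cineole-type ether) instead of bromide, or diaxial selectivity may be incomplete. The fallback changes the order of events so that no free hydroxyl is present; it sets out from epoxide 16 and comes back to the route at tribromo alcohol 18. Bromination of 16 (Br2, solid K2CO3 as acid scavenger, CH2Cl2, −78 °C) should give the dibromo epoxide F4. Opening F4 at C9 with LiBr/AcOH in THF, as in step 10, should give 18.

**Further compounds**

F1 | step 4 | (4S)-4-[(4R)-2,2,4-trimethyl-1,3-dioxolan-4-yl]cyclohex-2-en-1-one | C[C@]1(COC(C)(C)O1)[C@H]2CCC(=O)C=C2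
F2 | step 4 | 4-[(4R)-2,2,4-trimethyl-1,3-dioxolan-4-yl]cyclohexan-1-one | C[C@]1(COC(C)(C)O1)C2CCC(=O)CC2
F3 | step 4 | trimethyl({(4R)-4-[(4R)-2,2,4-trimethyl-1,3-dioxolan-4-yl]cyclohex-1-en-1-yl}oxy)silane | C[C@]1(COC(C)(C)O1)[C@@H]2CCC(O[Si](C)(C)C)=CC2
F4 | step 11 | (2R)-2-[(1R,3S,4S)-3,4-dibromo-4-methylcyclohexyl]-2-methyloxirane | C[C@]1(CO1)[C@@H]2CC[C@](C)(Br)[C@@H](Br)C2
F5 | step 12 | (4R)-limonene, (4R)-1-methyl-4-(prop-1-en-2-yl)cyclohex-1-ene | CC(=C)[C@@H]1CCC(C)=CC1
F6 | step 12 | (1S,2S,4R)-1,2-dibromo-4-[(2S)-1,2-dibromopropan-2-yl]-1-methylcyclohexane | C[C@@](Br)(CBr)[C@@H]1CC[C@](C)(Br)[C@@H](Br)C1
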